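## Structural features

Lasiodiplactone A is a tetracycle built on a benzene ring A that carries five contiguous substituents and one hydrogen: a methoxy group, a carboxyl carbon, an alkyl chain, a benzylic CH2 and an aryl oxygen. The carboxyl carbon and the chain on the neighbouring ring carbon are tied into the 12-membered lactone ring B, in which seven unfunctionalised CH2 groups lead from ring A to the (R)-configured O–CH(CH3) carbon. On the other flank the benzylic CH2 and the aryl oxygen belong to the dihydropyran ring C, which shares a C–C bond with the oxolane ring D. The ketal carbon (bearing CH3 and both ring oxygens), the ring-fusion CH and the CH(CH3) of ring D are three contiguous stereocentres (9aS, 3aS, 3S in furo[2,3-b]chromene numbering), with rings C and D cis-fused and the C-methyl of ring D trans to the benzylic CH2, whereas the fourth stereocentre, the carbinol of ring B, is remote and cannot be controlled by them. The fragile points are the mixed aryl alkyl ketal, which opens under acid, and the ring-fusion CH, which can epimerise whenever the ketal is open; the benzoate is flanked by two ortho substituents, so it is hard to make by acyl substitution but robust once made. The real difficulty is the combination of a regiodefined pentasubstituted arene, a macrolactone next to a shielded carbonyl, and an acid-sensitive ketal of defined configuration. The key step exploits the plain polymethylene chain of ring B: a C=C bond between the second and third chain carbons from the carbinol, far from the hindered ester and from ring A, can be closed by metathesis under neutral conditions on the finished ketal tricycle and then removed by hydrogenation.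

## Logic of the disconnections

**19 back to 18.** No skeletal bond is cut; a C=C bond is written into ring B between the second and third chain carbons from the carbinol. This is the only functionality the saturated chain can hide, and it prepares the ring for a metathesis cut. The forward step must reduce this alkene alone; there is no benzylic C–O bond to hydrogenolyse and the medium can be kept neutral for the ketal.

**18 back to 17.** The ring B alkene is cut. The macrocycle becomes an arene with two independent chains ending in terminal alkenes, each insulated from oxygen and from ring A by at least one CH2. The forward step must favour ring closure over chain growth and must not move the double bonds; it adds no stereocentre, so the complete stereotriad can be in place.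

**17 back to 15 and 16.** The bond cut is the O–C bond between the ester oxygen and the carbinol carbon, not the acyl C–O bond, because the carbonyl sits between two ortho substituents. This separates the only remote stereocentre as the small enantiopure 16. The forward step is then an SN2 displacement by the carboxylate of 15, which demands clean inversion and therefore the (S) configuration in 16.

**15 back to 12 and 13.** The bond between the benzylic carbon on ring A and the next chain carbon is cut. The methyl group so revealed in 12 is the only one ortho to the carboxylate and is uniquely acidified by it, and 13 is a commercial five-carbon electrophile. The forward step needs benzylic deprotonation at that methyl only, and it is placed before esterification so that the enantiopure ester never meets strong base.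

**12 back to 10.** The bond from ring A to the carboxyl carbon is cut, leaving bromine as a placeholder. A bromine is inert through all earlier steps and marks the position unambiguously. The forward step needs halogen–metal exchange (through 11) and carboxylation on a base-stable ketal.

**10 back to 8.** Two bonds at the ketal carbon are cut: aryl oxygen to ketal carbon, and ketal carbon to methyl. Ring C opens, the ketal stereocentre disappears (cis fusion dictates it), and the ketal carbon becomes the lactone carbonyl of 8. The forward step needs single addition of a methyl nucleophile (to 9) and an acid that both frees the phenol and closes the ketal.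

**8 back to 5 and 6.** The bond between the benzylic CH2 and the ring-fusion carbon is cut. This gives 5 as the benzylic electrophile and 7, the enolate of 6, whose existing methyl-bearing centre directs the new one trans. The forward step demands high trans selectivity, monoalkylation, and a phenol protecting group that tolerates a reactive benzylic bromide.

**5 back to 1 by way of 4, 3 and 2.** Functional group changes only: CH2Br from CH2OH from CHO, removal of the phenol protecting group, and cut of the aryl C–Br bond. Bromination is placed first, on the free phenol of 1, where para direction by OH gives the best chance of substitution between the methoxy and methyl groups.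

## Other disconnections considered

Alternative 1: The cut falls on two bonds of ring D made on a finished ring A/B macrolide: the C–CH3 bond and the bond from the ring-fusion carbon to the benzylic CH2 of ring C. In the forward sense CuBr·SMe2 (monovalent copper) with a chiral ferrocenyl diphosphine would add MeMgBr to 2(5H)-furanone A1. The bromomagnesium enolate A2 would be trapped anti to the new methyl by the macrolide benzylic bromide A3 to give the trans-disubstituted lactone A4, which would reach 19 by the methyl addition and ketalisation of step 6.
- In favour: two C–C bonds and both carbon stereocentres of ring D would arise in one operation from an achiral C4 unit, so the chiral-pool lactone 6 is not needed. On stereochemical economy this is the better plan. The trans relationship rests on the same anti-alkylation principle as step 5, where the two plans are equal.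
- Against: copper-catalysed enantioselective Grignard addition is best developed for enones, enoates and thioesters; a five-membered unsaturated lactone with the least reactive Grignard reagent is a marginal case. A2 is a weak nucleophile for benzylation, and A3, the most valuable component, would face residual MeMgBr. Any shortfall in enantioselectivity would show up as diastereomers of A4, because the ring B carbinol is already present.
- Comparison: structurally the pentasubstituted arene with a bromomethyl group beside a protected phenol must still be built inside the macrolide, so the regiochemical problem solved by choosing 1 is only relocated. Mechanistically the later MeLi addition must distinguish the butyrolactone from the macrolactone. In step count the plans are expected to be close, since A3 is itself about ten steps away.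

Alternative 2: Ring A is cut at two bonds: between the methoxy-bearing and the carboxyl-bearing carbons, and between the two alkyl-bearing carbons; rings B and D exist beforehand. The 12-membered ynolide A5 and the ketene-acetal diene A6 (silyl taken as tert-butyldimethylsilyl, oxolane methyl ketal on its terminal CH2) would combine in a thermal Diels–Alder reaction. Loss of methanol and desilylation would give the resorcylate A7, whose free phenol would close ring C on acid treatment.
- In favour: this is the more convergent plan, with two fragments of similar size and a shorter longest linear sequence. All five substituents of ring A are placed in one step with regiochemistry set by the polarisation of diene and ynoate. The hindered benzoate is never made by esterification. On these three points it equals or betters the chosen plan.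
- Against: a β-alkyl ynoate held in a macrocycle is a poor dienophile. A6 is substituted at its reacting terminus and must be a single geometric isomer able to reach the s-cis form. The bond between the two alkyl-bearing carbons joins two substituted centres, so the temperature needed may exceed what a ketene acetal and a methyl ketal tolerate. A5 needs its own macrocyclisation, so the ring B problem is moved, not removed.
- Comparison: the chosen plan closes ring B by a catalytic reaction with broad precedent at this ring size, whereas here the cycloaddition is the uncertain event. Both plans take the trans-disubstituted oxolane from the same kind of lactone alkylation. The total step count is estimated to be somewhat higher (two fragments of five to six steps each plus finishing steps), the linear count lower.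

Alternative 3: The cut removes the lactone C–O bond and the ring A bond between the carboxyl-bearing and chain-bearing carbons, so rings A and B go together and an open-chain polyketide remains. Heating the diketo-dioxinone A8 would release the acylketene A9 by retro-[4+2] loss of acetone. The remote (R)-carbinol would trap it as the 16-membered triketo lactone A10, and Cs2CO3 would drive transannular aldol condensation and aromatisation to the macrolide A11 with two free phenols.
- In favour: two rings and the whole resorcylate would form in one flask without a metal catalyst. The lactone forms by addition to a ketene, so ortho crowding does not matter, and the carbinol is used with retention. For building rings A and B alone this is the more elegant construction and at least the equal of a metathesis.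
- Against: A11 lacks what makes this target difficult. The O-methyl group must go on the chelated, less reactive phenol. The carbon substituent of ring C must be introduced ortho to the other phenol, beside the macrocyclic chain, and not at the more accessible position between the two oxygens. Rings C and D would then still need the chemistry of steps 5 and 6, now in the presence of the macrolactone.
- Comparison: structurally the chosen plan buys the substitution pattern with 1 and never faces this selectivity. Mechanistically the alternative is the more ambitious cascade. In step economy it is clearly longer for this target: a multi-step synthesis of A8, then at least seven steps after A11.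

Key step: step 10

Assumption: metathesis of 17 is taken to deliver the (E)-cycloalkene 18; the geometry of this alkene has no bearing on the route, because step 11 saturates it.

Remark on the chemistry: the phenol is carried as a MOM ether from step 2 to step 6, and the hexenyl chain is attached at the carboxylic acid stage (step 8), before the enantiopure ester is made in step 9.

## Route

Step 1
Reactants: 1 2-hydroxy-4-methoxy-6-methylbenzaldehyde
Product: 2 3-bromo-6-hydroxy-4-methoxy-2-methylbenzaldehyde
Conditions: NBS (1.0 equiv), MeCN, 0 °C → rt
Reagents that add atoms: N-bromosuccinimide, O=C1CCC(=O)N1Br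
Why: Electrophilic aromatic bromination; OH and OMe activate both free positions, but the one para to the stronger donor OH is not wedged between two oxygen substituents, so bromine should enter there, as in para-selective bromination of 2-hydroxy-4-methoxybenzaldehydes, and one equivalent at 0 °C limits dibromination.

Step 2
Reactants: 2 3-bromo-6-hydroxy-4-methoxy-2-methylbenzaldehyde
Product: 3 3-bromo-4-methoxy-6-(methoxymethoxy)-2-methylbenzaldehyde
Conditions: MOMCl, i-Pr2NEt, CH2Cl2, 0 °C → rt
Reagents that add atoms: chloromethyl methyl ether, COCCl
Why: Phenol O-alkylation with an α-chloro ether (MOM protection); the acetal prevents o-quinone methide formation when the benzylic bromide is made, survives hydride, phosphonium, enolate and MeLi conditions, and is removed by the same acid that closes the ketal in step 6.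

Step 3
Reactants: 3 3-bromo-4-methoxy-6-(methoxymethoxy)-2-methylbenzaldehyde
Product: 4 [3-bromo-4-methoxy-6-(methoxymethoxy)-2-methylphenyl]methanol
Conditions: NaBH4, MeOH/THF, 0 °C
Reagents that add atoms: none
Why: Borohydride reduction of an aryl aldehyde; the aryl bromide and the MOM acetal are inert.

Step 4
Reactants: 4 [3-bromo-4-methoxy-6-(methoxymethoxy)-2-methylphenyl]methanol
Product: 5 2-bromo-4-(bromomethyl)-1-methoxy-5-(methoxymethoxy)-3-methylbenzene
Conditions: CBr4, PPh3, CH2Cl2, 0 °C; filtered cold and used at once
Reagents that add atoms: tetrabromomethane, BrC(Br)(Br)Br
Why: Appel reaction; bromide displaces the alkoxyphosphonium group at a primary benzylic carbon under neutral conditions that leave the MOM acetal intact, and the electron-rich bromide is not stored but taken directly into step 5.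

Step 5
Reactants: 5 2-bromo-4-(bromomethyl)-1-methoxy-5-(methoxymethoxy)-3-methylbenzene; 6 (S)-4-methyldihydrofuran-2(3H)-one
Product: 8 (3S,4S)-3-{[3-bromo-4-methoxy-6-(methoxymethoxy)-2-methylphenyl]methyl}-4-methyloxolan-2-one, via lithium enolate 7 (not isolated)
Conditions: 6, LiN(i-Pr)2 (LDA), THF, −78 °C; then 5, −78 → −30 °C
Reagents that add atoms: none
Why: Alkylation of a γ-butyrolactone lithium enolate; the benzylic bromide approaches the planar enolate on the face opposite the C4 methyl group, so the new C3 centre is set trans to it (3S), the usual outcome for β-substituted butyrolactone enolates, and the aryl bromide is inert to the enolate at −78 °C.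

Step 6
Reactants: 8 (3S,4S)-3-{[3-bromo-4-methoxy-6-(methoxymethoxy)-2-methylphenyl]methyl}-4-methyloxolan-2-one
Product: 10 (3S,3aS,9aS)-6-bromo-7-methoxy-3,5,9a-trimethyl-2,3,3a,9a-tetrahydro-4H-furo[2,3-b]chromene, via lactol 9 (not isolated)
Conditions: MeLi (1.1 equiv), THF, −78 °C; then HCl/MeOH, −78 → 40 °C; concentrate; PPTS (cat.), CH2Cl2, 4 Å MS, rt
Reagents that add atoms: methyllithium, C[Li]
Why: Single addition of MeLi to the lactone gives a lithium lactolate that is stable at −78 °C and becomes lactol 9 on protonation; HCl/MeOH then cleaves the MOM acetal and the freed phenol captures the oxocarbenium ion of ring D (intramolecular ketalisation, driven to completion on removal of methanol). Only the cis ring fusion is feasible for this 6/5 ketal, so the ketal carbon (9aS) is dictated by the ring-fusion CH under thermodynamic control, and the trans arrangement of benzylic CH2 and C-methyl is also the more stable one should the ring-fusion centre equilibrate.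

Step 7
Reactants: 10 (3S,3aS,9aS)-6-bromo-7-methoxy-3,5,9a-trimethyl-2,3,3a,9a-tetrahydro-4H-furo[2,3-b]chromene
Product: 12 (3S,3aS,9aS)-7-methoxy-3,5,9a-trimethyl-2,3,3a,9a-tetrahydro-4H-furo[2,3-b]chromene-6-carboxylic acid, via aryllithium 11 (not isolated)
Conditions: n-BuLi, THF, −78 °C; CO2 (g), −78 → 0 °C; 1 M HCl to pH 3, 0 °C
Reagents that add atoms: carbon dioxide, O=C=O
Why: Bromine–lithium exchange on an electron-rich aryl bromide followed by carboxylation of the aryllithium; ketal and ethers are inert to n-BuLi at −78 °C, and brief cold acidification is tolerated because the closed ketal is the thermodynamic form under acid.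

Step 8
Reactants: 12 (3S,3aS,9aS)-7-methoxy-3,5,9a-trimethyl-2,3,3a,9a-tetrahydro-4H-furo[2,3-b]chromene-6-carboxylic acid; 13 5-bromopent-1-ene
Product: 15 (3S,3aS,9aS)-5-(hex-5-en-1-yl)-7-methoxy-3,9a-dimethyl-2,3,3a,9a-tetrahydro-4H-furo[2,3-b]chromene-6-carboxylic acid, via dilithio dianion 14 (not isolated)
Conditions: LiN(i-Pr)2 (LDA, 2.3 equiv), THF/DMPU, −78 → 0 °C; 13, −78 °C → rt; 1 M HCl to pH 3, 0 °C
Reagents that add atoms: none
Why: Carboxylate-directed lateral lithiation (alkylation of an o-toluic acid dianion); the amide base removes the carboxyl proton and then a proton of the only methyl group ortho to the carboxylate, and the benzylic lithium displaces bromide from primary bromide 13 by SN2. The lithium carboxylate cannot self-condense and no stereocentre is exposed to epimerisation.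

Step 9
Reactants: 15 (3S,3aS,9aS)-5-(hex-5-en-1-yl)-7-methoxy-3,9a-dimethyl-2,3,3a,9a-tetrahydro-4H-furo[2,3-b]chromene-6-carboxylic acid; 16 (S)-pent-4-en-2-ol
Product: 17 (2R)-pent-4-en-2-yl (3S,3aS,9aS)-5-(hex-5-en-1-yl)-7-methoxy-3,9a-dimethyl-2,3,3a,9a-tetrahydro-4H-furo[2,3-b]chromene-6-carboxylate
Conditions: PPh3, DIAD, toluene, 0 °C → rt
Reagents that add atoms: none
Why: Mitsunobu esterification; the hindered acid acts as the nucleophile and attacks the oxyphosphonium-activated carbinol carbon of 16 by SN2, so the shielded carbonyl is never attacked and the (S)-alcohol gives the (R)-ester with inversion.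

Step 10
Reactants: 17 (2R)-pent-4-en-2-yl (3S,3aS,9aS)-5-(hex-5-en-1-yl)-7-methoxy-3,9a-dimethyl-2,3,3a,9a-tetrahydro-4H-furo[2,3-b]chromene-6-carboxylate
Product: 18 (E)-didehydrolasiodiplactone A: the tetracycle of 19 with an E C=C bond in ring B between the second and third chain carbons counted from the (R)-carbinol, ketal tricycle (3S,3aS,9aS) unchanged
Conditions: (H2IMes)(PCy3)Cl2Ru=CHPh (second-generation Grubbs catalyst, 5 mol %), CH2Cl2 (1 mM), 40 °C
Reagents that add atoms: none
Why: Ring-closing olefin metathesis by the Chauvin mechanism: (H2IMes)(PCy3)Cl2Ru=CHPh loses PCy3, takes up one terminal alkene by [2+2] cycloaddition and cycloreversion, and the resulting alkylidene engages the second terminal alkene intramolecularly through a ruthenacyclobutane that collapses to the ring alkene and the methylidene Ru=CH2, which carries the cycle with loss of ethene. The closest known reaction type is the metathesis closure of 12-membered resorcylic macrolactones from ortho-alkenyl benzoates of alkenyl carbinols. Ring B is closed as a 12-membered cycloalkene by end-to-end union of two monosubstituted alkenes, the new C=C lying inside the ring at the second and third carbons from the carbinol. No stereocentre is formed and the four existing ones are untouched because the conditions are neutral and aprotic; the geometry of the new alkene is of no consequence, since step 11 saturates it. The step needs ring closure to beat oligomerisation, which high dilution, loss of ethene at reflux and the ortho placement of ester and hexenyl chain on the same flank of ring A should secure. It also needs the alkenes to stay in place: both are terminal, unhindered and separated from the ester oxygen and the arene by at least one CH2, and the mild temperature limits hydride-induced migration. The aryl alkyl ketal, the methoxy group and the hindered benzoate are inert to the carbene.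

Step 11
Reactants: 18 (E)-didehydrolasiodiplactone A
Product: 19 lasiodiplactone A
Conditions: H2 (1 atm), 10% Pd/C (palladium on carbon), EtOAc, rt
Reagents that add atoms: none
Why: Heterogeneous hydrogenation of a disubstituted alkene; there is no benzylic C–O bond open to hydrogenolysis (the lactone oxygen sits on a non-benzylic carbon and the ketal is not reduced), neutral EtOAc avoids ketal exchange, and saturation erases the alkene geometry whatever it is.

## Compound list

1 | 2-hydroxy-4-methoxy-6-methylbenzaldehyde | COc1cc(O)c(C=O)c(C)c1 | starting material
2 | 3-bromo-6-hydroxy-4-methoxy-2-methylbenzaldehyde | COc1cc(O)c(C=O)c(C)c1Br | intermediate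
3 | 3-bromo-4-methoxy-6-(methoxymethoxy)-2-methylbenzaldehyde | COCOc1cc(OC)c(Br)c(C)c1C=O | intermediate
4 | [3-bromo-4-methoxy-6-(methoxymethoxy)-2-methylphenyl]methanol | COCOc1cc(OC)c(Br)c(C)c1CO | intermediate
5 | 2-bromo-4-(bromomethyl)-1-methoxy-5-(methoxymethoxy)-3-methylbenzene | COCOc1cc(OC)c(Br)c(C)c1CBr | intermediate
6 | (S)-4-methyldihydrofuran-2(3H)-one | O=C1C[C@H](C)CO1 | starting material
7 | lithium (4S)-4-methyl-4,5-dihydrofuran-2-olate (lithium enolate of 6) | [Li]OC1=C[C@H](C)CO1 | intermediate (not isolated)
8 | (3S,4S)-3-{[3-bromo-4-methoxy-6-(methoxymethoxy)-2-methylphenyl]methyl}-4-methyloxolan-2-one | COCOc1cc(OC)c(Br)c(C)c1C[C@H]1[C@H](C)COC1=O | intermediate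
9 | (3S,4S)-3-{[3-bromo-4-methoxy-6-(methoxymethoxy)-2-methylphenyl]methyl}-2,4-dimethyloxolan-2-ol (both C2 epimers, in equilibrium with the open hydroxy ketone) | COCOc1cc(OC)c(Br)c(C)c1C[C@H]1[C@H](C)COC1(C)O | intermediate (not isolated)
10 | (3S,3aS,9aS)-6-bromo-7-methoxy-3,5,9a-trimethyl-2,3,3a,9a-tetrahydro-4H-furo[2,3-b]chromene | COc1cc2c(c(C)c1Br)C[C@H]1[C@H](C)CO[C@@]1(C)O2 | intermediate
11 | (3S,3aS,9aS)-6-lithio-7-methoxy-3,5,9a-trimethyl-2,3,3a,9a-tetrahydro-4H-furo[2,3-b]chromene | COc1cc2c(c(C)c1[Li])C[C@H]1[C@H](C)CO[C@@]1(C)O2 | intermediate (not isolated)
12 | (3S,3aS,9aS)-7-methoxy-3,5,9a-trimethyl-2,3,3a,9a-tetrahydro-4H-furo[2,3-b]chromene-6-carboxylic acid | COc1cc2c(c(C)c1C(=O)O)C[C@H]1[C@H](C)CO[C@@]1(C)O2 | intermediate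
13 | 5-bromopent-1-ene | C=CCCCBr | starting material
14 | lithium (3S,3aS,9aS)-5-(lithiomethyl)-7-methoxy-3,9a-dimethyl-2,3,3a,9a-tetrahydro-4H-furo[2,3-b]chromene-6-carboxylate | COc1cc2c(c(C[Li])c1C(=O)O[Li])C[C@H]1[C@H](C)CO[C@@]1(C)O2 | intermediate (not isolated)
15 | (3S,3aS,9aS)-5-(hex-5-en-1-yl)-7-methoxy-3,9a-dimethyl-2,3,3a,9a-tetrahydro-4H-furo[2,3-b]chromene-6-carboxylic acid | COc1cc2c(c(CCCCC=C)c1C(=O)O)C[C@H]1[C@H](C)CO[C@@]1(C)O2 | intermediate
16 | (S)-pent-4-en-2-ol | O[C@@H](C)CC=C | starting material
17 | (2R)-pent-4-en-2-yl (3S,3aS,9aS)-5-(hex-5-en-1-yl)-7-methoxy-3,9a-dimethyl-2,3,3a,9a-tetrahydro-4H-furo[2,3-b]chromene-6-carboxylate | COc1cc2c(c(CCCCC=C)c1C(=O)O[C@H](C)CC=C)C[C@H]1[C@H](C)CO[C@@]1(C)O2 | intermediate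
18 | (E)-didehydrolasiodiplactone A (E alkene in ring B, second/third chain carbons from the carbinol) | COc1cc2c(c(CCCC/C=C/C[C@@H](C)O3)c1C3=O)C[C@H]1[C@H](C)CO[C@@]1(C)O2 | intermediate
19 | lasiodiplactone A | COc1cc2c(c3c1C(=O)O[C@H](C)CCCCCCC3)C[C@H]1[C@H](C)CO[C@@]1(C)O2 | target

## Step count and least certain steps

Total step count: 11. Longest linear sequence: 11 steps (1 → 19); 6, 13 and 16 enter in steps 5, 8 and 9.

**Step 10 (key step).** The most likely failure is chain growth by intermolecular metathesis in place of ring closure. Alkene migration before closure, which would contract the ring, and slow turnover through coordination of the ester carbonyl to ruthenium are also possible. The fallback closes ring B at the ester bond and sets out from 15. Cross-metathesis of 15 with an excess of 16 under (H2IMes)(PCy3)Cl2Ru=CHPh would give the (E)-hydroxy acid F1, whose alkene geometry is again irrelevant. Hydrogenation over Pd/C would give the saturated (S)-hydroxy acid F2. Mitsunobu macrolactonisation (PPh3, DIAD, toluene, high dilution) would then close the lactone with inversion at the carbinol and return to the route at 19.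

**Step 1.** Bromine may enter at the position between the two oxygen substituents, or twice, because both free positions are activated. The fallback sets out from 1 and blocks the unwanted position sterically. Silylation (i-Pr3SiCl, imidazole, DMF) would give the silyl ether F3. NBS should then brominate only the position para to the silyloxy group to give the bromo silyl ether F4, and Bu4NF would return the route to 2.

**Step 5.** The electron-rich benzylic bromide may ionise and self-condense before it meets the enolate. Proton transfer from product to enolate can lead to double alkylation, and trans selectivity may erode. The fallback forms the same C–C bond by carbonyl addition and sets out from 3 and 6. Aldol addition of 7 to 3 at −78 °C would give the hydroxy lactone F5. Mesylation (MsCl, Et3N) to the mesylate F6 and elimination with DBU would give the arylidene lactone F7. Conjugate reduction with [(Ph3P)CuH]6 (monovalent copper), which spares aryl bromides, would give 8 together with its cis epimer F8. Equilibration with DBU in toluene toward the more stable trans isomer would return the route to 8.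

**Step 6.** A second methyl addition to the ring-opened ketone, enolisation of the lactone by MeLi, halogen–lithium exchange at the aryl bromide, or incomplete ketal closure while methanol is present could each lower the return. The fallback avoids organolithium addition and sets out from 8. Methylenation with Cp2TiMe2 (tetravalent titanium) in toluene at 70 °C would give the exocyclic enol ether F9. The same acid treatment would cleave the MOM group and add the phenol across the enol ether in the Markovnikov sense, returning to the route at 10.

**Step 8.** Incomplete second deprotonation, base-induced elimination of HBr from 13, or O-alkylation of the carboxylate could compete with C-alkylation. The fallback changes the order and the nature of the carbanion and sets out from 12. Mitsunobu esterification with 16 would give the (R)-pentenyl ester F10. Its ester-stabilised benzylic anion (LiN(i-Pr)2, THF, −78 °C) would be alkylated with 13, and the route is rejoined at 17.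

## Further compounds

F1 | step 10 | (3S,3aS,9aS)-5-[(5E,8S)-8-hydroxynon-5-en-1-yl]-7-methoxy-3,9a-dimethyl-2,3,3a,9a-tetrahydro-4H-furo[2,3-b]chromene-6-carboxylic acid | COc1cc2c(c(CCCC/C=C/C[C@H](C)O)c1C(=O)O)C[C@H]1[C@H](C)CO[C@@]1(C)O2
F2 | step 10 | (3S,3aS,9aS)-5-[(8S)-8-hydroxynonyl]-7-methoxy-3,9a-dimethyl-2,3,3a,9a-tetrahydro-4H-furo[2,3-b]chromene-6-carboxylic acid | COc1cc2c(c(CCCCCCC[C@H](C)O)c1C(=O)O)C[C@H]1[C@H](C)CO[C@@]1(C)O2
F3 | step 1 | 4-methoxy-2-methyl-6-{[tri(propan-2-yl)silyl]oxy}benzaldehyde | COc1cc(O[Si](C(C)C)(C(C)C)C(C)C)c(C=O)c(C)c1
F4 | step 1 | 3-bromo-4-methoxy-2-methyl-6-{[tri(propan-2-yl)silyl]oxy}benzaldehyde | COc1cc(O[Si](C(C)C)(C(C)C)C(C)C)c(C=O)c(C)c1Br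
F5 | step 5 | (3R,4S)-3-{[3-bromo-4-methoxy-6-(methoxymethoxy)-2-methylphenyl](hydroxy)methyl}-4-methyloxolan-2-one (3,4-trans, carbinol epimers) | COCOc1cc(OC)c(Br)c(C)c1C(O)[C@H]1[C@H](C)COC1=O
F6 | step 5 | [3-bromo-4-methoxy-6-(methoxymethoxy)-2-methylphenyl][(3R,4S)-4-methyl-2-oxooxolan-3-yl]methyl methanesulfonate | COCOc1cc(OC)c(Br)c(C)c1C(OS(C)(=O)=O)[C@H]1[C@H](C)COC1=O
F7 | step 5 | (3E,4S)-3-{[3-bromo-4-methoxy-6-(methoxymethoxy)-2-methylphenyl]methylidene}-4-methyloxolan-2-one | COCOc1cc(OC)c(Br)c(C)c1/C=C2\[C@H](C)COC2=O
F8 | step 5 | (3R,4S)-3-{[3-bromo-4-methoxy-6-(methoxymethoxy)-2-methylphenyl]methyl}-4-methyloxolan-2-one (cis epimer of 8) | COCOc1cc(OC)c(Br)c(C)c1C[C@@H]1[C@H](C)COC1=O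
F9 | step 6 | (3S,4S)-3-{[3-bromo-4-methoxy-6-(methoxymethoxy)-2-methylphenyl]methyl}-4-methyl-2-methylideneoxolane | COCOc1cc(OC)c(Br)c(C)c1C[C@H]1[C@H](C)COC1=C
F10 | step 8 | (2R)-pent-4-en-2-yl (3S,3aS,9aS)-7-methoxy-3,5,9a-trimethyl-2,3,3a,9a-tetrahydro-4H-furo[2,3-b]chromene-6-carboxylate | COc1cc2c(c(C)c1C(=O)O[C@H](C)CC=C)C[C@H]1[C@H](C)CO[C@@]1(C)O2
A1 | alternative 1 | 2(5H)-furanone | O=C1C=CCO1
A2 | alternative 1 | bromomagnesium (4S)-4-methyl-4,5-dihydrofuran-2-olate | Br[Mg]OC1=C[C@H](C)CO1
A3 | alternative 1 | 12-membered resorcylic lactone with MOM-protected phenol and a bromomethyl group between the OMOM-bearing and the chain-bearing ring carbons | COc1cc(OCOC)c(CBr)c2c1C(=O)O[C@H](C)CCCCCCC2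
A4 | alternative 1 | the same MOM-protected macrolide carrying a trans-[(3S,4S)-4-methyl-2-oxooxolan-3-yl]methyl group in place of the bromomethyl group | COc1cc(OCOC)c(C[C@H]3[C@H](C)COC3=O)c2c1C(=O)O[C@H](C)CCCCCCC2
A5 | alternative 2 | (12R)-12-methyl-1-oxacyclododec-3-yn-2-one (12-membered ynolide) | O=C1C#CCCCCCCC[C@@H](C)O1
A6 | alternative 2 | 1,1-dimethoxy-3-(tert-butyldimethylsilyloxy) diene carrying the (3S,4S)-2-methoxy-2,4-dimethyloxolan-3-yl group on its terminal CH2 | COC(OC)=CC(O[Si](C)(C)C(C)(C)C)=CC[C@H]1[C@H](C)COC1(C)OC
A7 | alternative 2 | resorcylic macrolide (rings A and B) with a free phenol next to the [(3S,4S)-2-methoxy-2,4-dimethyloxolan-3-yl]methyl side chain | COc1cc(O)c(C[C@H]3[C@H](C)COC3(C)OC)c2c1C(=O)O[C@H](C)CCCCCCC2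
A8 | alternative 3 | 6-[(12R)-12-hydroxy-2,4-dioxotridecyl]-2,2-dimethyl-4H-1,3-dioxin-4-one | CC1(C)OC(=O)C=C(CC(=O)CC(=O)CCCCCCC[C@@H](C)O)O1
A9 | alternative 3 | (15R)-15-hydroxyhexadec-1-ene-1,3,5,7-tetrone (acylketene) | O=C=CC(=O)CC(=O)CC(=O)CCCCCCC[C@@H](C)O
A10 | alternative 3 | (16R)-16-methyl-1-oxacyclohexadecane-2,4,6,8-tetrone (16-membered triketo lactone) | C[C@@H]1CCCCCCCC(=O)CC(=O)CC(=O)CC(=O)O1
A11 | alternative 3 | (R)-configured 12-membered resorcylic lactone without the O-methyl group, both phenols free | Oc1cc(O)cc2c1C(=O)O[C@H](C)CCCCCCC2
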